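## Retrosynthetic overview

1. Hippolide H ⇐ its tris-TBS ether ⇐ Pd-catalysed Negishi alkyl–alkenyl coupling at C13–C14, joining a West C1–C13 homoallylic zinc reagent to an East (E)-alkenyl iodide that already carries the butenolide.
2. West fragment: two Zr-catalysed syn-methylaluminations (C6=C7, C10=C11), a Negishi coupling with a silylbutynylzinc (C7–C8), oxirane opening (C11–C12), and a new Cu-catalysed asymmetric SN2′ alkylation of a methacrolein-derived bromo enol benzoate (C3–C4 bond, C3 stereocentre).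
3. East fragment: propargyl alcohol plus methyl (R)-glycidate (C17 from the chiral pool, C15–C16 by epoxide opening); syn-hydrostannation then iodination fixes the C14=C15 geometry.
4. Ring order: the only ring, the butenolide, is closed in the East fragment by Dieckmann condensation (tetronic acid), then enol triflate and Stille hydroxymethylation, before the fragments are joined.

Assumption: chain atoms are labelled C1 (isopropenyl CH2) to C17 (lactone CH), with C14′ the CH2OH carbon on C14; TBS = tert-butyldimethylsilyl, TMS = trimethylsilyl, TBSOCH2 = (TBS-oxy)methyl; pent-4-ynal (fallback only) is taken as a catalogue item.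

## Route

Step 1
Reactants: 1 but-3-yn-1-ol
Product: 3 4-(trimethylsilyl)but-3-yn-1-ol, via bis-silyl ether 2 (not isolated)
Conditions: n-BuLi (2.1 equiv), THF, −78 °C; TMSCl (2.2 equiv), −78 °C → rt; 1 M HCl, rt
Reagents that add atoms: chlorotrimethylsilane C[Si](C)(C)Cl
Why: Double deprotonation and bis-silylation, then selective acidic cleavage of the labile O–Si bond, leaves the alkyne C–H protected (silyl protection of a terminal alkyne).

Step 2
Reactants: 3 4-(trimethylsilyl)but-3-yn-1-ol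
Product: 4 (4-bromobut-1-yn-1-yl)trimethylsilane
Conditions: CBr4, PPh3, CH2Cl2, 0 °C
Reagents that add atoms: tetrabromomethane BrC(Br)(Br)Br
Why: Appel bromination turns the primary alcohol into the bromide that serves both organometallic reagents (steps 4 and 8) without touching the silylalkyne.

Step 3
Reactants: 5 methacrolein (2-methylprop-2-enal)
Product: 6 (E)-3-bromo-2-methylprop-1-en-1-yl benzoate
Conditions: PhCOBr (1.05 equiv), ZnCl2 (1 mol %), CH2Cl2, −20 °C → rt; E isomer purified by crystallisation or chromatography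
Reagents that add atoms: benzoyl bromide O=C(Br)c1ccccc1
Why: Conjugate (1,4-) addition of the acyl bromide across the enal gives the γ-benzoyloxy allyl bromide, the benzoyl group being the protecting group of the future C3 oxygen.

Step 4
Reactants: 4 (4-bromobut-1-yn-1-yl)trimethylsilane; 6 (E)-3-bromo-2-methylprop-1-en-1-yl benzoate
Product: 8 (R)-2-methyl-7-(trimethylsilyl)hept-1-en-6-yn-3-yl benzoate, via Grignard reagent 7 (not isolated)
Conditions: 4, Mg, Et2O, rt → 7; added over 2 h to 6, CuBr·SMe2 (3 mol %), (S,R)-Taniaphos (1-[α-(dimethylamino)-2-(diphenylphosphino)benzyl]-2-(diphenylphosphino)ferrocene, 3.6 mol %), CH2Cl2, −78 °C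
Reagents that add atoms: none
Why: Proposed new method: a copper-catalysed asymmetric allylic alkylation in which the chiral diphosphine–alkylcopper species adds anti-SN2′ to the γ-benzoyloxy allyl bromide 6; the 2-methyl group and the ester oxygen should hold the resulting σ-allyl trivalent copper intermediate at the oxygen-bearing carbon (disfavouring slippage to the linear enol ester), so that fast reductive elimination forms C3–C4 and sets C3 as R under ligand control; the closest known reaction is the Cu/ferrocenyl-diphosphine-catalysed SN2′ alkylation of 2-unsubstituted 3-bromopropenyl esters with Grignard reagents, and the 2-methyl substrate giving an isopropenyl carbinol ester has not been shown.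

Step 5
Reactants: 8 (R)-2-methyl-7-(trimethylsilyl)hept-1-en-6-yn-3-yl benzoate
Product: 9 (R)-2-methylhept-1-en-6-yn-3-ol
Conditions: K2CO3 (0.3 equiv), MeOH, rt
Reagents that add atoms: none
Why: Methanolysis (transesterification with acyl–oxygen cleavage) removes the benzoate and protodesilylates the alkyne in one operation without touching the C3–O bond.

Step 6
Reactants: 9 (R)-2-methylhept-1-en-6-yn-3-ol
Product: 10 (R)-3-(TBSO)-2-methylhept-1-en-6-yne
Conditions: TBSCl, imidazole, DMF, rt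
Reagents that add atoms: tert-butyldimethylsilyl chloride CC(C)(C)[Si](C)(C)Cl
Why: Standard silylation protects the secondary allylic alcohol against the organoaluminium and organozinc steps ahead.

Step 7
Reactants: 10 (R)-3-(TBSO)-2-methylhept-1-en-6-yne
Product: 12 (3R,6E)-3-(TBSO)-7-iodo-2,6-dimethylhepta-1,6-diene, via alkenylalane 11 (not isolated)
Conditions: AlMe3 (2.5 equiv), Cp2ZrCl2 (0.25 equiv), CH2Cl2, 0 °C → rt; I2 (1.2 equiv), THF, −30 → 0 °C
Reagents that add atoms: trimethylaluminium C[Al](C)C; iodine II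
Why: Zirconium-catalysed syn-carboalumination of the terminal alkyne (Negishi methylalumination) followed by iodinolysis with retention gives the E-trisubstituted alkenyl iodide, the 1,1-disubstituted alkene being inert.

Step 8
Reactants: 12 (3R,6E)-3-(TBSO)-7-iodo-2,6-dimethylhepta-1,6-diene; 4 (4-bromobut-1-yn-1-yl)trimethylsilane
Product: 14 (3R,6E)-3-(TBSO)-2,6-dimethyl-11-(trimethylsilyl)undeca-1,6-dien-10-yne, via alkylzinc bromide 13 (not isolated)
Conditions: 4, Zn dust, LiCl, THF, 50 °C → 13; then 12, PdCl2(dppf) (dppf = 1,1′-bis(diphenylphosphino)ferrocene, 3 mol %), THF, rt → 40 °C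
Reagents that add atoms: none
Why: Palladium-catalysed Negishi alkyl–alkenyl coupling forms C7–C8 with retention of the alkene geometry.

Step 9
Reactants: 14 (3R,6E)-3-(TBSO)-2,6-dimethyl-11-(trimethylsilyl)undeca-1,6-dien-10-yne
Product: 15 (3R,6E)-3-(TBSO)-2,6-dimethylundeca-1,6-dien-10-yne
Conditions: K2CO3 (0.3 equiv), MeOH–THF, rt
Reagents that add atoms: none
Why: Mild base-mediated protodesilylation frees the terminal alkyne while the TBS ether stays.

Step 10
Reactants: 15 (3R,6E)-3-(TBSO)-2,6-dimethylundeca-1,6-dien-10-yne; 16 oxirane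
Product: 19 (3E,7E,11R)-11-(TBSO)-4,8,12-trimethyltrideca-3,7,12-trien-1-ol, via alkenylalane 17 (not isolated), via lithium alanate 18 (not isolated)
Conditions: AlMe3 (2.5 equiv), Cp2ZrCl2 (0.25 equiv), CH2Cl2, rt; volatiles evaporated; n-BuLi (1.1 equiv), THF–hexane, −78 °C; oxirane (3 equiv), −78 → 0 °C; H2O work-up
Reagents that add atoms: trimethylaluminium C[Al](C)C
Why: A second Negishi methylalumination sets the C10=C11 E-alkene, and the derived alanate opens oxirane with retention at the alkenyl carbon to append C12–C13.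

Step 11
Reactants: 19 (3E,7E,11R)-11-(TBSO)-4,8,12-trimethyltrideca-3,7,12-trien-1-ol
Product: 20 (3R,6E,10E)-3-(TBSO)-13-iodo-2,6,10-trimethyltrideca-1,6,10-triene
Conditions: I2, PPh3, imidazole, CH2Cl2, 0 °C
Reagents that add atoms: iodine II
Why: Appel-type (Garegg–Samuelsson) iodination of the primary alcohol gives the homoallylic iodide for zinc insertion.

Step 12
Reactants: 21 prop-2-yn-1-ol
Product: 22 3-(TBSO)prop-1-yne
Conditions: TBSCl, imidazole, CH2Cl2, rt
Reagents that add atoms: tert-butyldimethylsilyl chloride CC(C)(C)[Si](C)(C)Cl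
Why: Silylation protects the C14′ oxygen before acetylide formation.

Step 13
Reactants: 22 3-(TBSO)prop-1-yne; 23 methyl (R)-oxirane-2-carboxylate
Product: 25 methyl (R)-6-(TBSO)-2-hydroxyhex-4-ynoate, via lithium acetylide 24 (not isolated)
Conditions: 22 (1.5 equiv), n-BuLi, THF, −78 °C → 24; BF3·OEt2 (1.5 equiv), −78 °C; then 23, −78 °C, 1 h; aq. NH4Cl
Reagents that add atoms: none
Why: Yamaguchi–Hirao alkynylation opens the Lewis-acid-activated epoxide at its CH2 carbon (C15–C16 bond) faster than the acetylide adds to the ester, so the C17 stereocentre of the glycidate is carried over untouched as R.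

Step 14
Reactants: 25 methyl (R)-6-(TBSO)-2-hydroxyhex-4-ynoate
Product: 26 methyl (R)-2-acetoxy-6-(TBSO)hex-4-ynoate
Conditions: Ac2O, pyridine, DMAP (5 mol %), CH2Cl2, 0 °C → rt
Reagents that add atoms: acetic anhydride CC(=O)OC(C)=O
Why: O-Acetylation puts the two carbons that become C2 and C3 of the butenolide on the C17 oxygen.

Step 15
Reactants: 26 methyl (R)-2-acetoxy-6-(TBSO)hex-4-ynoate
Product: 27 (R)-5-[4-(TBSO)but-2-yn-1-yl]-4-hydroxyfuran-2(5H)-one
Conditions: LiN(SiMe3)2 (2.5 equiv), THF, −78 → −20 °C; cold 1 M HCl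
Reagents that add atoms: none
Why: Dieckmann (intramolecular Claisen) condensation of the kinetically deprotonated acetyl group onto the methyl ester closes the butenolide ring as a tetronic acid with C17 retained at low temperature.

Step 16
Reactants: 27 (R)-5-[4-(TBSO)but-2-yn-1-yl]-4-hydroxyfuran-2(5H)-one
Product: 28 (R)-2-[4-(TBSO)but-2-yn-1-yl]-5-oxo-2,5-dihydrofuran-3-yl trifluoromethanesulfonate
Conditions: Tf2O (1.1 equiv), i-Pr2NEt (1.2 equiv), CH2Cl2, −78 °C
Reagents that add atoms: trifluoromethanesulfonic anhydride O=S(=O)(OS(=O)(=O)C(F)(F)F)C(F)(F)F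
Why: O-Triflation of the vinylogous acid gives the enol triflate needed for cross-coupling.

Step 17
Reactants: 28 (R)-2-[4-(TBSO)but-2-yn-1-yl]-5-oxo-2,5-dihydrofuran-3-yl trifluoromethanesulfonate
Product: 29 (R)-5-[4-(TBSO)but-2-yn-1-yl]-4-(hydroxymethyl)furan-2(5H)-one
Conditions: Bu3SnCH2OH (1.4 equiv), Pd(PPh3)4 (5 mol %), LiCl (3 equiv), 1,4-dioxane, 90 °C
Reagents that add atoms: (tributylstannyl)methanol CCCC[Sn](CO)(CCCC)CCCC
Why: Stille hydroxymethylation of the electron-poor enol triflate installs the ring CH2OH under neutral conditions that do not epimerise C17.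

Step 18
Reactants: 29 (R)-5-[4-(TBSO)but-2-yn-1-yl]-4-(hydroxymethyl)furan-2(5H)-one
Product: 30 (R)-5-[4-(TBSO)but-2-yn-1-yl]-4-(TBSOCH2)furan-2(5H)-one
Conditions: TBSCl, imidazole, DMF, rt
Reagents that add atoms: tert-butyldimethylsilyl chloride CC(C)(C)[Si](C)(C)Cl
Why: Silylation masks the free hydroxyl before the organotin and organozinc steps.

Step 19
Reactants: 30 (R)-5-[4-(TBSO)but-2-yn-1-yl]-4-(TBSOCH2)furan-2(5H)-one
Product: 31 (R)-5-[(E)-4-(TBSO)-3-(tributylstannyl)but-2-en-1-yl]-4-(TBSOCH2)furan-2(5H)-one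
Conditions: Bu3SnH (1.3 equiv, slow addition), PdCl2(PPh3)2 (3 mol %), THF, 0 °C → rt
Reagents that add atoms: tributyltin hydride CCCC[SnH](CCCC)CCCC
Why: Palladium-catalysed syn-hydrostannation puts tin on the alkyne carbon next to the propargylic oxygen (C14) and hydrogen cis to it on C15, which fixes the future C14=C15 geometry.

Step 20
Reactants: 31 (R)-5-[(E)-4-(TBSO)-3-(tributylstannyl)but-2-en-1-yl]-4-(TBSOCH2)furan-2(5H)-one
Product: 32 (R)-5-[(E)-4-(TBSO)-3-iodobut-2-en-1-yl]-4-(TBSOCH2)furan-2(5H)-one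
Conditions: I2 (1.05 equiv), CH2Cl2, 0 °C
Reagents that add atoms: iodine II
Why: Iododestannylation proceeds with retention of the alkene geometry.

Step 21
Reactants: 20 (3R,6E,10E)-3-(TBSO)-13-iodo-2,6,10-trimethyltrideca-1,6,10-triene; 32 (R)-5-[(E)-4-(TBSO)-3-iodobut-2-en-1-yl]-4-(TBSOCH2)furan-2(5H)-one
Product: 34 (R)-5-[(2Z,6E,10E,14R)-14-(TBSO)-3-(TBSOCH2)-7,11,15-trimethylhexadeca-2,6,10,15-tetraen-1-yl]-4-(TBSOCH2)furan-2(5H)-one, via alkylzinc iodide 33 (not isolated)
Conditions: 20 (1.3 equiv), Zn dust, LiCl, THF, 40 °C → 33; then 32, PdCl2(dppf) (5 mol %), THF–DMF, rt → 45 °C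
Reagents that add atoms: none
Why: Palladium-catalysed Negishi alkyl–alkenyl coupling forms the key C13–C14 bond with retention, giving the Z-configured C14=C15 alkene under neutral conditions that spare the base-sensitive butenolide.

Step 22
Reactants: 34 (R)-5-[(2Z,6E,10E,14R)-14-(TBSO)-3-(TBSOCH2)-7,11,15-trimethylhexadeca-2,6,10,15-tetraen-1-yl]-4-(TBSOCH2)furan-2(5H)-one
Product: 35 Hippolide H
Conditions: HF·pyridine, pyridine–THF, 0 °C → rt
Reagents that add atoms: none
Why: Global fluoride desilylation under non-basic conditions frees the three hydroxyls without epimerising the butenolide γ-carbon or ionising the allylic alcohols.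

## Compound list

1 | but-3-yn-1-ol | C#CCCO | starting material
2 | trimethyl{[4-(trimethylsilyl)but-3-yn-1-yl]oxy}silane | C[Si](C)(C)C#CCCO[Si](C)(C)C | intermediate
3 | 4-(trimethylsilyl)but-3-yn-1-ol | C[Si](C)(C)C#CCCO | intermediate
4 | (4-bromobut-1-yn-1-yl)trimethylsilane | C[Si](C)(C)C#CCCBr | intermediate
5 | methacrolein (2-methylprop-2-enal) | C=C(C)C=O | starting material
6 | (E)-3-bromo-2-methylprop-1-en-1-yl benzoate | O=C(O/C=C(C)/CBr)c1ccccc1 | intermediate
7 | [4-(trimethylsilyl)but-3-yn-1-yl]magnesium bromide | C[Si](C)(C)C#CCC[Mg]Br | intermediate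
8 | (R)-2-methyl-7-(trimethylsilyl)hept-1-en-6-yn-3-yl benzoate | C=C(C)[C@H](OC(=O)c1ccccc1)CCC#C[Si](C)(C)C | intermediate
9 | (R)-2-methylhept-1-en-6-yn-3-ol | C=C(C)[C@H](O)CCC#C | intermediate
10 | (R)-tert-butyldimethyl[(2-methylhept-1-en-6-yn-3-yl)oxy]silane | C=C(C)[C@H](O[Si](C)(C)C(C)(C)C)CCC#C | intermediate
11 | {(1E,5R)-5-[(tert-butyldimethylsilyl)oxy]-2,6-dimethylhepta-1,6-dien-1-yl}dimethylalane | C=C(C)[C@H](O[Si](C)(C)C(C)(C)C)CC/C(C)=C/[Al](C)C | intermediate
12 | (3R,6E)-tert-butyl[(7-iodo-2,6-dimethylhepta-1,6-dien-3-yl)oxy]dimethylsilane | C=C(C)[C@H](O[Si](C)(C)C(C)(C)C)CC/C(C)=C/I | intermediate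
13 | [4-(trimethylsilyl)but-3-yn-1-yl]zinc bromide | C[Si](C)(C)C#CCC[Zn]Br | intermediate
14 | (3R,6E)-tert-butyldimethyl{[2,6-dimethyl-11-(trimethylsilyl)undeca-1,6-dien-10-yn-3-yl]oxy}silane | C=C(C)[C@H](O[Si](C)(C)C(C)(C)C)CC/C(C)=C/CCC#C[Si](C)(C)C | intermediate
15 | (3R,6E)-tert-butyl[(2,6-dimethylundeca-1,6-dien-10-yn-3-yl)oxy]dimethylsilane | C=C(C)[C@H](O[Si](C)(C)C(C)(C)C)CC/C(C)=C/CCC#C | intermediate
16 | oxirane | C1CO1 | starting material
17 | {(1E,5E,9R)-9-[(tert-butyldimethylsilyl)oxy]-2,6,10-trimethylundeca-1,5,10-trien-1-yl}dimethylalane | C=C(C)[C@H](O[Si](C)(C)C(C)(C)C)CC/C(C)=C/CC/C(C)=C/[Al](C)C | intermediate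
18 | lithium butyl{(1E,5E,9R)-9-[(tert-butyldimethylsilyl)oxy]-2,6,10-trimethylundeca-1,5,10-trien-1-yl}dimethylalanate | [Li+].C=C(C)[C@H](O[Si](C)(C)C(C)(C)C)CC/C(C)=C/CC/C(C)=C/[Al-](C)(C)CCCC | intermediate
19 | (3E,7E,11R)-11-[(tert-butyldimethylsilyl)oxy]-4,8,12-trimethyltrideca-3,7,12-trien-1-ol | C=C(C)[C@H](O[Si](C)(C)C(C)(C)C)CC/C(C)=C/CC/C(C)=C/CCO | intermediate
20 | (3R,6E,10E)-tert-butyl[(13-iodo-2,6,10-trimethyltrideca-1,6,10-trien-3-yl)oxy]dimethylsilane | C=C(C)[C@H](O[Si](C)(C)C(C)(C)C)CC/C(C)=C/CC/C(C)=C/CCI | intermediate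
21 | prop-2-yn-1-ol | C#CCO | starting material
22 | tert-butyldimethyl(prop-2-yn-1-yloxy)silane | C#CCO[Si](C)(C)C(C)(C)C | intermediate
23 | methyl (R)-oxirane-2-carboxylate | COC(=O)[C@H]1CO1 | starting material
24 | lithium 3-[(tert-butyldimethylsilyl)oxy]prop-1-yn-1-ide | [Li]C#CCO[Si](C)(C)C(C)(C)C | intermediate
25 | methyl (R)-6-[(tert-butyldimethylsilyl)oxy]-2-hydroxyhex-4-ynoate | COC(=O)[C@H](O)CC#CCO[Si](C)(C)C(C)(C)C | intermediate
26 | methyl (R)-2-acetoxy-6-[(tert-butyldimethylsilyl)oxy]hex-4-ynoate | COC(=O)[C@H](OC(C)=O)CC#CCO[Si](C)(C)C(C)(C)C | intermediate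
27 | (R)-5-{4-[(tert-butyldimethylsilyl)oxy]but-2-yn-1-yl}-4-hydroxyfuran-2(5H)-one | CC(C)(C)[Si](C)(C)OCC#CC[C@H]1OC(=O)C=C1O | intermediate
28 | (R)-2-{4-[(tert-butyldimethylsilyl)oxy]but-2-yn-1-yl}-5-oxo-2,5-dihydrofuran-3-yl trifluoromethanesulfonate | CC(C)(C)[Si](C)(C)OCC#CC[C@H]1OC(=O)C=C1OS(=O)(=O)C(F)(F)F | intermediate
29 | (R)-5-{4-[(tert-butyldimethylsilyl)oxy]but-2-yn-1-yl}-4-(hydroxymethyl)furan-2(5H)-one | CC(C)(C)[Si](C)(C)OCC#CC[C@H]1OC(=O)C=C1CO | intermediate
30 | (R)-5-{4-[(tert-butyldimethylsilyl)oxy]but-2-yn-1-yl}-4-{[(tert-butyldimethylsilyl)oxy]methyl}furan-2(5H)-one | CC(C)(C)[Si](C)(C)OCC#CC[C@H]1OC(=O)C=C1CO[Si](C)(C)C(C)(C)C | intermediate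
31 | (R)-5-[(E)-4-[(tert-butyldimethylsilyl)oxy]-3-(tributylstannyl)but-2-en-1-yl]-4-{[(tert-butyldimethylsilyl)oxy]methyl}furan-2(5H)-one | CCCC[Sn](CCCC)(CCCC)/C(=C/C[C@H]1OC(=O)C=C1CO[Si](C)(C)C(C)(C)C)CO[Si](C)(C)C(C)(C)C | intermediate
32 | (R)-5-[(E)-4-[(tert-butyldimethylsilyl)oxy]-3-iodobut-2-en-1-yl]-4-{[(tert-butyldimethylsilyl)oxy]methyl}furan-2(5H)-one | I/C(=C/C[C@H]1OC(=O)C=C1CO[Si](C)(C)C(C)(C)C)CO[Si](C)(C)C(C)(C)C | intermediate
33 | [(3E,7E,11R)-11-[(tert-butyldimethylsilyl)oxy]-4,8,12-trimethyltrideca-3,7,12-trien-1-yl]zinc iodide | C=C(C)[C@H](O[Si](C)(C)C(C)(C)C)CC/C(C)=C/CC/C(C)=C/CC[Zn]I | intermediate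
34 | (R)-5-[(2Z,6E,10E,14R)-14-[(tert-butyldimethylsilyl)oxy]-3-{[(tert-butyldimethylsilyl)oxy]methyl}-7,11,15-trimethylhexadeca-2,6,10,15-tetraen-1-yl]-4-{[(tert-butyldimethylsilyl)oxy]methyl}furan-2(5H)-one | C=C(C)[C@H](O[Si](C)(C)C(C)(C)C)CC/C(C)=C/CC/C(C)=C/CC/C(=C/C[C@H]1OC(=O)C=C1CO[Si](C)(C)C(C)(C)C)CO[Si](C)(C)C(C)(C)C | intermediate
35 | Hippolide H = (R)-5-[(2Z,6E,10E,14R)-14-hydroxy-3-(hydroxymethyl)-7,11,15-trimethylhexadeca-2,6,10,15-tetraen-1-yl]-4-(hydroxymethyl)furan-2(5H)-one | C=C(C)[C@H](O)CC/C(C)=C/CC/C(C)=C/CC/C(=C/C[C@H]1OC(=O)C=C1CO)CO | target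

## Step count and risk

Total step count: 22.
Longest linear sequence: 12 steps (1, 2, 4, 5, 6, 7, 8, 9, 10, 11, 21, 22). The East branch (12–20, then 21 and 22) is 11 steps.

The three steps most likely to fail:

**Step 4 (proposed new Cu-catalysed SN2′ alkylation).** The risks are the E/Z purity of 6, branched versus linear selectivity with the 2-methyl group, the level of ee, and the sense of induction. The (S,R) ligand is chosen by analogy; the configuration is to be checked by Mosher ester analysis of 9, and the antipodal ligand used if it comes out S. The fallback uses known chemistry only, sets out from pent-4-ynal F1 and prop-1-en-2-ylmagnesium bromide F2, and comes back to the route at 9. Grignard addition (THF, −78 °C) gives rac-2-methylhept-1-en-6-yn-3-ol F3. Dess–Martin oxidation gives 2-methylhept-1-en-6-yn-3-one F4. Corey–Bakshi–Shibata reduction ((S)-Me-CBS oxazaborolidine, catecholborane, toluene, −78 °C) then gives 9 as the R alcohol, the isopropenyl group acting as the large substituent. Compound 4 is still made by steps 1 and 2 for step 8.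

**Step 19 (regiochemistry of the hydrostannation).** The homopropargylic lactone oxygen competes weakly with the propargylic silyl ether, so some C15-stannyl isomer may form. The fallback replaces the ether's inductive bias by hydroxyl-directed addition on the unprotected propargylic alcohol and re-orders the protecting-group steps; it sets out from 29 and comes back at 32. Desilylation of 29 (HF·pyridine, THF) gives (R)-5-(4-hydroxybut-2-yn-1-yl)-4-(hydroxymethyl)furan-2(5H)-one F5. Hydroxyl-directed syn-hydrostannation of this primary 2-alkyn-1-ol (Bu3SnH, PdCl2(PPh3)2, THF) gives (R)-5-[(E)-4-hydroxy-3-(tributylstannyl)but-2-en-1-yl]-4-(hydroxymethyl)furan-2(5H)-one F6. Iodine then gives (R)-5-[(E)-4-hydroxy-3-iodobut-2-en-1-yl]-4-(hydroxymethyl)furan-2(5H)-one F7, and double silylation (TBSCl, imidazole, DMF) gives 32.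

**Step 21 (fragment union).** Zinc insertion into 20 and coupling to the α-branched alkenyl iodide 32 must outrun protodezincation and reduction of the iodide. The fallback drops the preformed organozinc for a nickel-catalysed reductive cross-electrophile coupling; it sets out from 20 and 32 and comes back at 34. The two iodides are coupled directly with NiBr2(dme) (10 mol %), 4,4′-di-tert-butyl-2,2′-bipyridine and Mn powder in DMA at rt, which keeps the alkene geometry and stays non-basic; it makes no new compound (none F0).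

Further compounds
F1 | step 4 | pent-4-ynal | C#CCCC=O
F2 | step 4 | prop-1-en-2-ylmagnesium bromide | C=C(C)[Mg]Br
F3 | step 4 | rac-2-methylhept-1-en-6-yn-3-ol | C=C(C)C(O)CCC#C
F4 | step 4 | 2-methylhept-1-en-6-yn-3-one | C=C(C)C(=O)CCC#C
F5 | step 19 | (R)-5-(4-hydroxybut-2-yn-1-yl)-4-(hydroxymethyl)furan-2(5H)-one | OCC#CC[C@H]1OC(=O)C=C1CO
F6 | step 19 | (R)-5-[(E)-4-hydroxy-3-(tributylstannyl)but-2-en-1-yl]-4-(hydroxymethyl)furan-2(5H)-one | CCCC[Sn](CCCC)(CCCC)/C(=C/C[C@H]1OC(=O)C=C1CO)CO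
F7 | step 19 | (R)-5-[(E)-4-hydroxy-3-iodobut-2-en-1-yl]-4-(hydroxymethyl)furan-2(5H)-one | I/C(=C/C[C@H]1OC(=O)C=C1CO)CO
F0 | step 21 | none | none
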